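## Retrosynthetic overview

1. The strategy rests on the oxepene ring (O1, quaternary C2, C3, C4, C5=C6, C7). O1 is bonded to C2, and C2 is β to the aryl ketone through the exocyclic methylene Cα, so the ring is the conjugate adduct of a C7 allylic alcohol and a 2-alkyl-3-aroylacrylate.
2. Target ⇒ acidolysis of the tert-butyl ester and MOM ethers, and Mitsunobu esterification with p-coumaric acid ⇒ oxepene 23 ⇒ O1–C2 oxa-Michael closure (the only ring closure, sets C2) ⇒ seco hydroxy aroylacrylate 22.
3. 22 ⇒ C2=Cα by Horner–Wadsworth–Emmons reaction of α-phosphono ester 15 with arylglyoxal 19; 15 ⇒ ester 12 by C-phosphorylation of its enolate.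
4. 12 ⇒ C4–C5 by Negishi coupling of (Z)-iodoalkene 9 with the zinc reagent of tert-butyl 4-bromobutanoate; 9 ⇒ anti-carbomagnesiation and iodination of propargyl alcohol with the side-chain Grignard reagent, made from 5-bromo-2-methylpent-2-ene by (E)-selective allylic oxidation.

Key step: step 11

## Remarks and assumption

- Assumption: the sense of induction of the catalyst on this substrate class cannot be derived from precedent. The route is written with one enantiomer of the tert-leucine-derived iminophosphorane–thiourea, SMILES CC(C)(C)C(NC(=S)Nc1cc(C(F)(F)F)cc(C(F)(F)F)c1)CN=P(c1ccc(OC)cc1)(c1ccc(OC)cc1)c1ccc(OC)cc1. This structure does not show the hand of the catalyst, which can be made from tert-leucine of either series.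
- The C2 carboxyl is carried as a tert-butyl ester. A simple alkyl ester would need hydroxide at the end, which would attack the coumarate and open the β-alkoxy ketone by E1cB elimination. The tert-butyl ester falls together with the MOM ethers in one acidic step and cannot lactonise onto the C7 hydroxyl.
- The C7 hydroxyl is masked as a triethylsilyl ether until the acceptor is in place, so that it is released under acid and no racemic closure occurs under the basic olefination conditions.
- p-Coumaric acid is used unprotected, because Mitsunobu esterification selects the carboxyl over the phenol.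

## Route

Step 1
Reactants: 1 5-bromo-2-methylpent-2-ene
Product: 2 (E)-5-bromo-2-methylpent-2-en-1-ol
Conditions: SeO2 (0.3 equiv), t-BuOOH (70% aq, 2.5 equiv), salicylic acid (0.1 equiv), CH2Cl2, 0 °C → rt
Reagents that add atoms: tert-butyl hydroperoxide CC(C)(C)OO (stoichiometric oxygen source); selenium dioxide O=[Se]=O (catalytic oxygen carrier)
Why: The Sharpless SeO2/t-BuOOH allylic oxidation (ene reaction, then [2,3]-sigmatropic shift) hydroxylates the methyl group trans to the chain of a gem-dimethyl trisubstituted alkene, which sets the (E) side-chain alkene, and stopping short of full conversion limits over-oxidation to the enal.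

Step 2
Reactants: 2 (E)-5-bromo-2-methylpent-2-en-1-ol
Product: 3 (E)-(5-bromo-2-methylpent-2-enyloxy)(tert-butyl)dimethylsilane
Conditions: TBSCl, imidazole, DMF, 0 °C → rt
Reagents that add atoms: tert-butyldimethylsilyl chloride CC(C)(C)[Si](C)(C)Cl
Why: Standard silylation of a primary allylic alcohol, giving an ether that tolerates Grignard formation.

Step 3
Reactants: 3 (E)-(5-bromo-2-methylpent-2-enyloxy)(tert-butyl)dimethylsilane; 4 propargyl alcohol
Product: 8 (Z)-3-iodo-2-[(E)-5-(tert-butyldimethylsilyloxy)-4-methylpent-3-enyl]prop-2-en-1-ol, via bromomagnesium prop-2-ynoxide 5 (not isolated), via homoallylic Grignard reagent 6 (not isolated), via cyclic alkenylmagnesium alkoxide 7 (not isolated)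
Conditions: (a) 3 (1.4 equiv), Mg turnings, THF, rt → 40 °C; (b) 4, EtMgBr (1.0 equiv), THF/Et2O, 0 °C; then CuI (15 mol %) and the Grignard solution, 0 °C → rt; (c) I2, THF, −20 °C → rt
Reagents that add atoms: iodine II
Why: Duboudin-type CuI-catalysed anti-carbomagnesiation of the propargylic alkoxide puts the alkyl group on the internal alkyne carbon and magnesium on the terminal carbon within a five-membered chelate, so iodinolysis with retention should give the (Z)-iodoalkene with iodine cis to CH2OH, which fixes the later C5=C6 geometry.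

Step 4
Reactants: 8 (Z)-3-iodo-2-[(E)-5-(tert-butyldimethylsilyloxy)-4-methylpent-3-enyl]prop-2-en-1-ol
Product: 9 triethylsilyl ether of 8
Conditions: TESCl, imidazole, CH2Cl2, 0 °C
Reagents that add atoms: triethylsilyl chloride CC[Si](CC)(CC)Cl
Why: Standard silylation, which places on the future C7 oxygen a group that can later be removed by mild acid in the presence of the primary TBS ether.

Step 5
Reactants: 9 triethylsilyl ether of 8; 10 tert-butyl 4-bromobutanoate
Product: 12 tert-butyl (5Z,9E)-11-(tert-butyldimethylsilyloxy)-10-methyl-6-[(triethylsilyloxy)methyl]undeca-5,9-dienoate, via alkylzinc bromide 11 (not isolated)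
Conditions: 10, Zn dust (activated with BrCH2CH2Br and Me3SiCl), LiCl, THF, 45 °C; then 9, Pd(PPh3)4 (5 mol %), THF, rt → 45 °C
Reagents that add atoms: none
Why: Negishi coupling of a primary alkylzinc bromide with an alkenyl iodide (oxidative addition to zerovalent palladium, transmetalation, reductive elimination) forms C4–C5 with retention of the (Z) geometry and tolerates the ester and both silyl ethers.

Step 6
Reactants: 12 tert-butyl (5Z,9E)-11-(tert-butyldimethylsilyloxy)-10-methyl-6-[(triethylsilyloxy)methyl]undeca-5,9-dienoate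
Product: 15 tert-butyl (5Z,9E)-2-(diethoxyphosphoryl)-11-(tert-butyldimethylsilyloxy)-10-methyl-6-[(triethylsilyloxy)methyl]undeca-5,9-dienoate (racemic at C2), via lithium ester enolate 13 (not isolated), via phosphonite 14 (not isolated)
Conditions: LDA (1.15 equiv), THF, −78 °C; ClP(OEt)2 (1.2 equiv), −78 °C → rt; then H2O2 (30% aq), 0 °C
Reagents that add atoms: diethyl chlorophosphite CCOP(Cl)OCC; hydrogen peroxide OO
Why: C-phosphinylation of an ester enolate with a trivalent phosphorus chloride followed by oxidation of the phosphonite (the Wiemer route to α-phosphono esters) should place the phosphonate on C2 without touching the alkenes or silyl ethers.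

Step 7
Reactants: 16 2',5'-dihydroxyacetophenone
Product: 17 2',5'-bis(methoxymethoxy)acetophenone
Conditions: NaH (2.4 equiv), DMF, 0 °C; MOMCl (2.5 equiv), 0 °C → rt, under argon
Reagents that add atoms: chloromethyl methyl ether COCCl
Why: Williamson-type O-alkylation of both phenoxides, with NaH needed to engage the hydrogen-bonded ortho hydroxyl.

Step 8
Reactants: 17 2',5'-bis(methoxymethoxy)acetophenone
Product: 19 2-[2,5-bis(methoxymethoxy)phenyl]-2-oxoacetaldehyde, via glyoxal hydrate 18 (not isolated)
Conditions: SeO2 (1.3 equiv), 1,4-dioxane/H2O (30:1), 90 °C; Celite filtration; azeotropic drying with toluene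
Reagents that add atoms: selenium dioxide O=[Se]=O
Why: Riley oxidation of an aryl methyl ketone gives the arylglyoxal, obtained as its hydrate and dehydrated azeotropically before use, and the MOM ethers are expected to tolerate the weakly acidic, largely organic medium.

Step 9
Reactants: 15 tert-butyl (5Z,9E)-2-(diethoxyphosphoryl)-11-(tert-butyldimethylsilyloxy)-10-methyl-6-[(triethylsilyloxy)methyl]undeca-5,9-dienoate; 19 2-[2,5-bis(methoxymethoxy)phenyl]-2-oxoacetaldehyde
Product: 21 tert-butyl (2E,5Z,9E)-2-{2-[2,5-bis(methoxymethoxy)phenyl]-2-oxoethylidene}-11-(tert-butyldimethylsilyloxy)-10-methyl-6-[(triethylsilyloxy)methyl]undeca-5,9-dienoate, via sodium phosphonate carbanion 20 (not isolated)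
Conditions: NaH (0.95 equiv relative to 15), THF, 0 °C; then 19 (1.2 equiv), −78 → 0 °C
Reagents that add atoms: none
Why: Horner–Wadsworth–Emmons olefination at the aldehyde carbonyl of the non-enolisable glyoxal, far more electrophilic than its ketone, should give the aroylacrylate with the aroyl group trans to the ester (E), while the triethylsilyl ether keeps the C7 oxygen from adding under the basic conditions.

Step 10
Reactants: 21 tert-butyl (2E,5Z,9E)-2-{2-[2,5-bis(methoxymethoxy)phenyl]-2-oxoethylidene}-11-(tert-butyldimethylsilyloxy)-10-methyl-6-[(triethylsilyloxy)methyl]undeca-5,9-dienoate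
Product: 22 tert-butyl (2E,5Z,9E)-2-{2-[2,5-bis(methoxymethoxy)phenyl]-2-oxoethylidene}-11-(tert-butyldimethylsilyloxy)-6-(hydroxymethyl)-10-methylundeca-5,9-dienoate (seco hydroxy aroylacrylate)
Conditions: PPTS (0.2 equiv), MeOH/CH2Cl2 (1:1), 0 °C; used directly in step 11
Reagents that add atoms: none
Why: Acid-catalysed methanolysis cleaves a primary triethylsilyl ether much faster than a primary TBS ether and leaves the aryl MOM ethers and tert-butyl ester alone, and the non-basic medium avoids premature racemic ring closure.

Step 11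
Reactants: 22 seco hydroxy aroylacrylate
Product: 23 tert-butyl (2R)-2-{2-[2,5-bis(methoxymethoxy)phenyl]-2-oxoethyl}-6-[(E)-5-(tert-butyldimethylsilyloxy)-4-methylpent-3-enyl]-2,3,4,7-tetrahydrooxepine-2-carboxylate
Conditions: iminophosphorane–thiourea catalyst of the remark above (10 mol %, whichever enantiomer gives (2R)-23), toluene (0.02 M), −20 °C; AcOH quench at −20 °C, rapid filtration through silica
Reagents that add atoms: none
Why: Proposed new method: the iminophosphorane nitrogen takes the proton of the C7 hydroxyl while the thiourea binds the aryl ketone, so that this oxygen (the future O1) adds to C2 of the (E)-aroylacrylate, β to the ketone, and the ketone enolate is then protonated at Cα by the iminophosphoranium; the closest known reaction type is the intramolecular oxa-Michael addition of alcohols to enones and enoates under bifunctional iminophosphorane or cinchona thiourea/squaramide catalysis, which gives five- and six-membered ethers. The oxepene closes 7-exo-trig, whereas attack at Cα would be an 8-endo closure at a position activated only by the ester and leading to the less stable ester enolate. C2 is the only stereocentre and its configuration is set by the catalyst alone, which differentiates the two faces of the trisubstituted acceptor held between thiourea and iminophosphoranium. The step needs regioselection for C2, which the ketone polarisation secures; chemoselection against chromanone formation and lactonisation, which the MOM ethers and the tert-butyl ester secure; and a reachable seven-membered ring, which the (Z)-C5=C6 alkene secures by holding the C7 hydroxyl and C4 on the same side. Low temperature, a non-polar solvent, high dilution and the acidic quench are meant to keep retro-addition and γ-deprotonation at C3 from eroding the enantiomeric purity.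

Step 12
Reactants: 23 protected oxepene
Product: 24 tert-butyl (2R)-2-{2-[2,5-bis(methoxymethoxy)phenyl]-2-oxoethyl}-6-[(E)-5-hydroxy-4-methylpent-3-enyl]-2,3,4,7-tetrahydrooxepine-2-carboxylate
Conditions: HF·pyridine, pyridine, THF, 0 °C → rt
Reagents that add atoms: none
Why: Buffered fluoride desilylation frees the side-chain alcohol without a basic medium that could open the β-alkoxy ketone by retro-oxa-Michael reaction, so C2 is not scrambled.

Step 13
Reactants: 24 side-chain allylic alcohol; 25 p-coumaric acid ((E)-3-(4-hydroxyphenyl)prop-2-enoic acid)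
Product: 26 tert-butyl (2R)-2-{2-[2,5-bis(methoxymethoxy)phenyl]-2-oxoethyl}-6-[(E)-5-{[(E)-3-(4-hydroxyphenyl)prop-2-enoyl]oxy}-4-methylpent-3-enyl]-2,3,4,7-tetrahydrooxepine-2-carboxylate
Conditions: 25 (1.5 equiv), PPh3 (1.5 equiv), DIAD (1.4 equiv), THF, 0 °C → rt
Reagents that add atoms: none
Why: Mitsunobu esterification of a primary allylic alcohol is chemoselective for the carboxyl of a phenolic acid, because only the carboxylic acid is acidic enough to protonate the betaine and act as the nucleophile.

Step 14
Reactants: 26 protected coumarate ester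
Product: 27 (2R)-2-[2-(2,5-dihydroxyphenyl)-2-oxoethyl]-6-[(E)-5-{[(E)-3-(4-hydroxyphenyl)prop-2-enoyl]oxy}-4-methylpent-3-enyl]-2,3,4,7-tetrahydrooxepine-2-carboxylic acid (target)
Conditions: TFA/CH2Cl2 (1:4), H2O (5 equiv), 0 °C → rt
Reagents that add atoms: none
Why: Acidolysis removes the tert-butyl ester (as isobutene) and both aryl MOM acetals in one operation, and the two trisubstituted alkenes are slowed towards protonation by their allylic C–O bonds while C2, lacking any acidic hydrogen, is untouched.

## Compound list

1 | 5-bromo-2-methylpent-2-ene | CC(C)=CCCBr | starting material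
2 | (E)-5-bromo-2-methylpent-2-en-1-ol | C/C(=C\CCBr)CO | intermediate
3 | (E)-(5-bromo-2-methylpent-2-enyloxy)(tert-butyl)dimethylsilane | C/C(=C\CCBr)CO[Si](C)(C)C(C)(C)C | intermediate
4 | propargyl alcohol (prop-2-yn-1-ol) | C#CCO | starting material
5 | bromomagnesium prop-2-ynoxide | C#CCO[Mg]Br | intermediate (not isolated)
6 | [(E)-5-(tert-butyldimethylsilyloxy)-4-methylpent-3-enyl]magnesium bromide | C/C(=C\CC[Mg]Br)CO[Si](C)(C)C(C)(C)C | intermediate (not isolated)
7 | cyclic alkenylmagnesium alkoxide (4-substituted 2,5-dihydro-1,2-oxamagnesole) | C/C(=C\CCC1=C[Mg]OC1)CO[Si](C)(C)C(C)(C)C | intermediate (not isolated)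
8 | (Z)-3-iodo-2-[(E)-5-(tert-butyldimethylsilyloxy)-4-methylpent-3-enyl]prop-2-en-1-ol | C/C(=C\CC/C(CO)=C/I)CO[Si](C)(C)C(C)(C)C | intermediate
9 | triethylsilyl ether of 8 | C/C(=C\CC/C(CO[Si](CC)(CC)CC)=C/I)CO[Si](C)(C)C(C)(C)C | intermediate
10 | tert-butyl 4-bromobutanoate | CC(C)(C)OC(=O)CCCBr | starting material
11 | (4-tert-butoxy-4-oxobutyl)zinc bromide | CC(C)(C)OC(=O)CCC[Zn]Br | intermediate (not isolated)
12 | tert-butyl (5Z,9E)-11-(tert-butyldimethylsilyloxy)-10-methyl-6-[(triethylsilyloxy)methyl]undeca-5,9-dienoate | C/C(=C\CC/C(CO[Si](CC)(CC)CC)=C/CCCC(=O)OC(C)(C)C)CO[Si](C)(C)C(C)(C)C | intermediate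
13 | lithium enolate of 12 (alkyl trans to OLi) | C/C(=C\CC/C(CO[Si](CC)(CC)CC)=C/CC/C=C(/O[Li])OC(C)(C)C)CO[Si](C)(C)C(C)(C)C | intermediate (not isolated)
14 | α-(diethoxyphosphanyl) ester (phosphonite, racemic) | C/C(=C\CC/C(CO[Si](CC)(CC)CC)=C/CCC(C(=O)OC(C)(C)C)P(OCC)OCC)CO[Si](C)(C)C(C)(C)C | intermediate (not isolated)
15 | tert-butyl (5Z,9E)-2-(diethoxyphosphoryl)-11-(tert-butyldimethylsilyloxy)-10-methyl-6-[(triethylsilyloxy)methyl]undeca-5,9-dienoate (racemic) | C/C(=C\CC/C(CO[Si](CC)(CC)CC)=C/CCC(C(=O)OC(C)(C)C)P(=O)(OCC)OCC)CO[Si](C)(C)C(C)(C)C | intermediate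
16 | 2',5'-dihydroxyacetophenone | CC(=O)c1cc(O)ccc1O | starting material
17 | 2',5'-bis(methoxymethoxy)acetophenone | CC(=O)c1cc(OCOC)ccc1OCOC | intermediate
18 | 1-[2,5-bis(methoxymethoxy)phenyl]-2,2-dihydroxyethanone (glyoxal hydrate) | OC(O)C(=O)c1cc(OCOC)ccc1OCOC | intermediate (not isolated)
19 | 2-[2,5-bis(methoxymethoxy)phenyl]-2-oxoacetaldehyde | O=CC(=O)c1cc(OCOC)ccc1OCOC | intermediate
20 | sodium salt of phosphonate 15 | [Na+].C/C(=C\CC/C(CO[Si](CC)(CC)CC)=C/CC[C-](C(=O)OC(C)(C)C)P(=O)(OCC)OCC)CO[Si](C)(C)C(C)(C)C | intermediate (not isolated)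
21 | tert-butyl (2E,5Z,9E)-2-{2-[2,5-bis(methoxymethoxy)phenyl]-2-oxoethylidene}-11-(tert-butyldimethylsilyloxy)-10-methyl-6-[(triethylsilyloxy)methyl]undeca-5,9-dienoate | C/C(=C\CC/C(CO[Si](CC)(CC)CC)=C/CC/C(C(=O)OC(C)(C)C)=C\C(=O)c1cc(OCOC)ccc1OCOC)CO[Si](C)(C)C(C)(C)C | intermediate
22 | seco hydroxy aroylacrylate: tert-butyl (2E,5Z,9E)-2-{2-[2,5-bis(methoxymethoxy)phenyl]-2-oxoethylidene}-11-(tert-butyldimethylsilyloxy)-6-(hydroxymethyl)-10-methylundeca-5,9-dienoate | C/C(=C\CC/C(CO)=C/CC/C(C(=O)OC(C)(C)C)=C\C(=O)c1cc(OCOC)ccc1OCOC)CO[Si](C)(C)C(C)(C)C | intermediate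
23 | tert-butyl (2R)-2-{2-[2,5-bis(methoxymethoxy)phenyl]-2-oxoethyl}-6-[(E)-5-(tert-butyldimethylsilyloxy)-4-methylpent-3-enyl]-2,3,4,7-tetrahydrooxepine-2-carboxylate | C/C(=C\CCC1=CCC[C@@](CC(=O)c2cc(OCOC)ccc2OCOC)(C(=O)OC(C)(C)C)OC1)CO[Si](C)(C)C(C)(C)C | intermediate
24 | tert-butyl (2R)-2-{2-[2,5-bis(methoxymethoxy)phenyl]-2-oxoethyl}-6-[(E)-5-hydroxy-4-methylpent-3-enyl]-2,3,4,7-tetrahydrooxepine-2-carboxylate | C/C(=C\CCC1=CCC[C@@](CC(=O)c2cc(OCOC)ccc2OCOC)(C(=O)OC(C)(C)C)OC1)CO | intermediate
25 | p-coumaric acid | O=C(O)/C=C/c1ccc(O)cc1 | starting material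
26 | tert-butyl (2R)-2-{2-[2,5-bis(methoxymethoxy)phenyl]-2-oxoethyl}-6-[(E)-5-{[(E)-3-(4-hydroxyphenyl)prop-2-enoyl]oxy}-4-methylpent-3-enyl]-2,3,4,7-tetrahydrooxepine-2-carboxylate | C/C(=C\CCC1=CCC[C@@](CC(=O)c2cc(OCOC)ccc2OCOC)(C(=O)OC(C)(C)C)OC1)COC(=O)/C=C/c1ccc(O)cc1 | intermediate
27 | (2R)-2-[2-(2,5-dihydroxyphenyl)-2-oxoethyl]-6-[(E)-5-{[(E)-3-(4-hydroxyphenyl)prop-2-enoyl]oxy}-4-methylpent-3-enyl]-2,3,4,7-tetrahydrooxepine-2-carboxylic acid | C/C(=C\CCC1=CCC[C@@](CC(=O)c2cc(O)ccc2O)(C(=O)O)OC1)COC(=O)/C=C/c1ccc(O)cc1 | target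

## Step count and risks

Total step count: 14. Longest linear sequence: 12 steps (steps 1–6 and 9–14, from 1 to 27); steps 7 and 8 make the arylglyoxal branch.

Steps most likely to fail:

1. Step 11 (key step). The catalyst may discriminate poorly between the two faces of the trisubstituted acceptor in a seven-membered transition state. Enantiomeric purity may also be eroded by retro-addition under the basic catalyst, or the acceptor geometry scrambled by γ-deprotonation at C3. Fallback with known chemistry: from 22 the ring is closed under thermodynamic control with an achiral base (catalytic t-BuOK in THF at 0 °C, or DBU in toluene). This should give 23 together with its mirror image, tert-butyl (2S)-2-{2-[2,5-bis(methoxymethoxy)phenyl]-2-oxoethyl}-6-[(E)-5-(tert-butyldimethylsilyloxy)-4-methylpent-3-enyl]-2,3,4,7-tetrahydrooxepine-2-carboxylate F1. The two are separated by preparative chromatography on a polysaccharide chiral stationary phase. The unwanted enantiomer F1 is returned to the racemate with the same base (retro-addition to 22 and re-closure) and resolved again. The fallback sets out from 22 and rejoins the route at 23.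

2. Step 9. The α-branched phosphonate may give poor E/Z control, its anion may attack the ketone carbonyl or degrade the glyoxal, and the product may deconjugate under base. Fallback: from ester 12 the enolate 13 is regenerated (LDA, THF, −78 °C) and added to glyoxal 19 to give the aldol adduct tert-butyl 2-{2-[2,5-bis(methoxymethoxy)phenyl]-1-hydroxy-2-oxoethyl}-substituted dienoate F2 as a diastereomer mixture. Mesylation (MsCl, Et3N, CH2Cl2, 0 °C) gives the mesylate F3, and DBU then effects E1cB elimination through the ester enolate to the thermodynamically favoured (E)-aroylacrylate, with catalytic iodine available to equilibrate any (Z) isomer. The fallback sets out from 12 and rejoins the route at 21.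

3. Step 14. Under Brønsted acid the trisubstituted alkenes may be protonated, the allylic C–O bonds may ionise, the hydroquinone ring may be substituted by formaldehyde equivalents, and the freed ortho phenol may close a chromanone after retro-oxa-Michael opening. Fallback by silyl transfer in a buffered, non-protic medium: from 26, TMSOTf with 2,2'-bipyridyl and 2,6-lutidine (CH2Cl2, 0 °C) should convert the aryl MOM ethers into aryl trimethylsilyl ethers and the tert-butyl ester into the trimethylsilyl ester, and silylate the coumarate phenol. This gives the tetrakis(trimethylsilyl) derivative F4, which is hydrolysed under neutral conditions (THF/pH 7 buffer, rt) to the target. The fallback sets out from 26 and rejoins the route at 27.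

## Further compounds

F1 | step 11 | tert-butyl (2S)-2-{2-[2,5-bis(methoxymethoxy)phenyl]-2-oxoethyl}-6-[(E)-5-(tert-butyldimethylsilyloxy)-4-methylpent-3-enyl]-2,3,4,7-tetrahydrooxepine-2-carboxylate (enantiomer of 23) | C/C(=C\CCC1=CCC[C@](CC(=O)c2cc(OCOC)ccc2OCOC)(C(=O)OC(C)(C)C)OC1)CO[Si](C)(C)C(C)(C)C
F2 | step 9 | aldol adduct of 12 and 19 (β-hydroxy γ-keto ester, diastereomer mixture) | C/C(=C\CC/C(CO[Si](CC)(CC)CC)=C/CCC(C(=O)OC(C)(C)C)C(O)C(=O)c1cc(OCOC)ccc1OCOC)CO[Si](C)(C)C(C)(C)C
F3 | step 9 | methanesulfonate of F2 | C/C(=C\CC/C(CO[Si](CC)(CC)CC)=C/CCC(C(=O)OC(C)(C)C)C(OS(C)(=O)=O)C(=O)c1cc(OCOC)ccc1OCOC)CO[Si](C)(C)C(C)(C)C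
F4 | step 14 | tetrakis(trimethylsilyl) derivative of 27 (three aryl silyl ethers and the silyl ester) | C/C(=C\CCC1=CCC[C@@](CC(=O)c2cc(O[Si](C)(C)C)ccc2O[Si](C)(C)C)(C(=O)O[Si](C)(C)C)OC1)COC(=O)/C=C/c1ccc(O[Si](C)(C)C)cc1
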